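# Gymconopin D: ring A by Diels–Alder benzannulation of an aryl alkynyl ketone

## The problem

Gymconopin D (16) is an achiral bibenzyl built around a 1,2,3,5-tetrasubstituted benzene, ring A. Ring A carries methoxy groups at C3 and C5, a 2-(3-hydroxyphenyl)ethyl arm at C1 (ring B) and a 4-hydroxybenzyl arm at C2 (ring C, joined through C7). There is no stereocentre, so the whole difficulty is regiochemical: C7 sits at the most crowded position of ring A, between the C3 methoxy group and the C1 chain. Electrophilic substitution on a preformed 3,5-dimethoxybibenzyl would have to choose between C2, the position between the two methoxy groups, and the activated ring B. The four oxygen atoms must be told apart: two are methyl ethers on ring A and two are free phenols on rings B and C, so the phenols must travel under a group that comes off at the end without touching aryl methyl ethers. The fragile part is the electron-rich diarylmethane: a cation at C7 is stabilised by the ortho and para methoxy groups and can alkylate ring B through the two-carbon tether, closing a seven-membered ring. The key step is made possible by the pattern of ring A: C3–C4–C5–C6 read O, H, O, H, the imprint of a 1,1-dialkoxy-3-silyloxybutadiene, and C1–C2 carry both carbon arms, the imprint of a disubstituted alkyne that becomes a correctly polarised ynone when C7 is a ketone.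

## Retrosynthesis

**16 ⇒ 15.** The two O–benzyl bonds on rings B and C are cut last. Free phenols would not survive n-BuLi, the acid chloride or the methylation of the ring A phenol, and methyl ethers could not be told from those of ring A. Bis-benzyl ether 15 already has every carbon of the target. The forward step must cleave aryl benzyl ethers by hydrogenolysis and leave the diarylmethane and the methyl ethers alone.

**15 ⇒ 14 ⇒ 13.** The C7 methylene is traced back through carbinol 14 to diaryl ketone 13; no skeletal bond is cut. The ketone is kept because it activates and polarises the alkyne in the ring-forming step and because it arrives already bonded to ring C. Attaching ring C to a finished ring A by benzylic cross-coupling would cost more steps. The forward steps need a hydride strong enough for a hindered, electron-rich benzophenone and a deoxygenation in which hydride capture of the C7 cation outruns attack by ring B.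

**13 ⇒ 12.** The O–CH3 bond at C5 is cut. The C5 oxygen enters as a silyl enol ether, so it appears as a phenol after aromatisation. That phenol is para to the ketone, acidic, and the only free hydroxyl in 12, so the methylation needs no selectivity.

**12 ⇒ 7 + 9.** Ring A is opened at C6–C1 and C2–C3. Cutting C2–C7 instead, by acylation of a resorcinol ether, would hand the regiochemistry back to arene substitution. The chosen cut dissolves the tetrasubstituted arene into two acyclic pieces, ynone 7 and diene 9, each with its substituents already in place. The forward reaction must be a regioselective (4+2) cycloaddition that aromatises by loss of methanol and gives up its silyl group on work-up.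

**7 ⇒ 5 + 6.** The C7–C(sp) bond is cut to terminal alkyne 5 and acid chloride 6, joined by an acyl Sonogashira coupling. Adding the alkyne at the aldehyde oxidation level and oxidising afterwards would form the same bond in two steps instead of one. The forward coupling must beat alkyne dimerisation, and the ynone must tolerate the amine.

**5 ⇒ 4 ⇒ 1 + 2.** The CH2–CH2 bond of the future bridge is cut between the propargylic and the benzylic carbon, with a silyl group on the alkyne terminus (4). The neighbouring cut, C(sp)–CH2, would need a 2-arylethyl electrophile that eliminates easily. The precursors are 1-(trimethylsilyl)propyne (1) and benzylic bromide 2, both commercial. The forward steps are propargylic lithiation, SN2 alkylation at the propargyl rather than the allenyl terminus, and protodesilylation.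

**9 ⇒ 8.** The O–Si bond is cut: diene 9 is the silyl enol ether of 4,4-dimethoxybut-3-en-2-one (8). The forward step must silylate the methyl ketone enolate on oxygen without hydrolysing the ketene acetal.

## Roads not taken

**Alternative 1:** the ethano bridge is cut on both sides of a vinylboron linchpin.
- **Forward step:** the aryllithium from 1-bromo-2-[4-(benzyloxy)benzyl]-3,5-dimethoxybenzene A2 adds to the vinylboronic ester A3. The resulting ate complex reacts with 3-(benzyloxy)phenyl triflate A4 under Pd(OAc)2 and a chiral ferrocenyl bisphosphine. Ring A migrates from boron to carbon as palladium delivers ring B from triflate A4, giving the secondary benzylic boronate A1.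
- **Merits:** it is the most convergent of the four plans. Both bridge bonds form in one late step, and protodeboronation of A1 would give 15, one step from the target. It needs no redox change at C7 and varies ring B easily. In these respects it is better than the chosen plan.
- **Weak points:** A2 is itself a 1,2,3,5-tetrasubstituted arene, so the central regiochemical problem is moved back, not solved. The migrating aryl group has a bulky ortho substituent. The step also makes a stereocentre and a C–B bond that must both be erased, with an expensive ligand.
- **Comparison:** the chosen plan is less convergent, but ring A is assembled with its regiochemistry fixed by polarity, from cheap components and with no discarded functionality beyond one oxygen atom.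

**Alternative 2:** ring A is cut at C4–C5 and C6–C1.
- **Forward step:** pyrone A6 undergoes a Diels–Alder reaction with the ketene acetal 1,1-dimethoxyethene A7; loss of CO2 and methanol gives benzoate A5.
- **Merits:** both methoxy groups arrive as methyl ethers, so the phenol methylation disappears. The addition of ketene acetal A7 to an ester-bearing pyrone is probably a more reliable cycloaddition than that of an internal ynone. Here the alternative is as good or better.
- **Weak points:** A6 is a fully substituted heterocycle that needs its own multistep synthesis. C7 arrives as an ester on a 2,6-disubstituted ring without ring C. The ester must be reduced and ring C added by aryl-metal addition at the aldehyde level to reach carbinol 14, which is more steps than the two from 12.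
- **Comparison:** the chosen plan pays one methylation but brings ring C and the correct C7 carbon in with the alkyne.

**Alternative 3:** ring A is cut at C2–C1 in a biomimetic fold.
- **Forward step:** triketo ester A9 is enolised at the carbon bearing the ester and the benzyl group (Cs2CO3). Aldol closure onto the distal ketone, dehydration, and acid-induced ester cleavage with loss of CO2 give resorcinol A8.
- **Merits:** the end game is shorter than in the chosen plan. Double O-methylation of A8 gives 15, and hydrogenolysis gives 16, with no redox work at C7.
- **Weak points:** the required nucleophile is the most hindered and least acidic of the enolisable positions of A9 and must form a quaternary centre. The doubly activated methylenes can fold differently, by aldol closure from the other chain end or by pyrone formation through attack of an enol oxygen on the ester. A9 is also a sensitive polycarbonyl compound whose assembly needs iterative enolate acylations.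
- **Comparison:** the chosen plan is two steps longer after ring formation, but its regiochemistry is enforced by the polarity of two stable components, whereas that of Alternative 3 is only biased.

Key step: step 5

Assumption: ketone 8 and acid chloride 6 are taken as catalogue compounds, and diene 9 is treated as a hydrolysis-sensitive reagent that is distilled and used at once.

## Route

Step 1
Reactants: 1 1-(trimethylsilyl)propyne; 2 3-(benzyloxy)benzyl bromide
Product: 4 {4-[3-(benzyloxy)phenyl]but-1-yn-1-yl}trimethylsilane, via lithiated 1-(trimethylsilyl)propyne 3 (not isolated)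
Conditions: n-BuLi, THF, –78 → –20 °C; then 2, –78 °C → rt
Reagents that add atoms: none
Why: Propargylic deprotonation of 1 gives organolithium 3, which is alkylated by benzylic bromide 2 in an SN2 reaction; the silyl group blocks the alkyne terminus and steers the ambident anion to the propargyl rather than the allenyl product. Aryl benzyl ethers are inert to these conditions.

Step 2
Reactants: 4 {4-[3-(benzyloxy)phenyl]but-1-yn-1-yl}trimethylsilane
Product: 5 1-(benzyloxy)-3-(but-3-yn-1-yl)benzene
Conditions: K2CO3, MeOH/THF, rt
Reagents that add atoms: none
Why: Base-catalysed methanolysis of the C(sp)–Si bond (protodesilylation of an alkynylsilane); nothing else in 4 reacts with K2CO3 in methanol.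

Step 3
Reactants: 5 1-(benzyloxy)-3-(but-3-yn-1-yl)benzene; 6 4-(benzyloxy)benzoyl chloride
Product: 7 1-[4-(benzyloxy)phenyl]-5-[3-(benzyloxy)phenyl]pent-2-yn-1-one
Conditions: PdCl2(PPh3)2 (2 mol %), CuI (4 mol %), Et3N (1.2 equiv), THF, rt, argon
Reagents that add atoms: none
Why: Acyl Sonogashira coupling: acid chloride 6 adds oxidatively to zerovalent palladium generated from PdCl2(PPh3)2, the alkyne is transferred with the help of CuI and Et3N, and reductive elimination gives the ynone. Alkyl acetylenes and 4-alkoxybenzoyl chlorides are standard partners at room temperature, where decarbonylation does not compete.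

Step 4
Reactants: 8 4,4-dimethoxybut-3-en-2-one
Product: 9 1,1-dimethoxy-3-(trimethylsilyloxy)buta-1,3-diene
Conditions: Me3SiCl, Et3N, ZnCl2 (cat.), toluene, 40 °C; filtration, distillation under reduced pressure
Reagents that add atoms: chlorotrimethylsilane, C[Si](C)(C)Cl
Why: Silyl enol ether formation under the amine/ZnCl2/chlorosilane conditions used for 1-alkoxy-3-silyloxybutadienes; only the methyl group can be enolised, and O-silylation of the cross-conjugated enolate gives the 2-silyloxydiene. Water is excluded because both the ketene acetal and the silyl enol ether hydrolyse easily.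

Step 5
Reactants: 7 1-[4-(benzyloxy)phenyl]-5-[3-(benzyloxy)phenyl]pent-2-yn-1-one; 9 1,1-dimethoxy-3-(trimethylsilyloxy)buta-1,3-diene
Product: 12 [4-(benzyloxy)phenyl]{2-[2-(3-benzyloxyphenyl)ethyl]-4-hydroxy-6-methoxyphenyl}methanone, via dimethoxycyclohexadiene cycloadduct 10 (not isolated), via aryl trimethylsilyl ether 11 (not isolated)
Conditions: 9 (2.5 equiv), toluene, 80 → 110 °C, sealed tube; then 1 M HCl, THF, rt
Reagents that add atoms: none
Why: This is a Diels–Alder benzannulation in which diene 9, a vinylogous ketene acetal with its largest HOMO coefficient on the terminal CH2 (future C6), meets ynone 7, whose largest LUMO coefficient lies on the alkyne carbon β to the carbonyl (future C1, bearing the arylethyl chain), so the C6–C1 bond leads in a strongly asynchronous cycloaddition and the ketene acetal carbon (C3) bonds to the α-carbon (C2). Ring A closes in this (4+2) mode, four carbons from the diene and two from the alkyne, as cyclohexa-1,4-diene 10. In 10 the acetal carbon C3 lies across the ring from the C6 methylene, so 1,4-elimination of methanol aromatises it to aryl silyl ether 11, and dilute acid on work-up cleaves the O–Si bond to give phenol 12. The closest known reaction type is the thermal cycloaddition of 1,1-dialkoxy-3-silyloxybutadienes with 2-alkynoates and alkynyl ketones, which gives resorcinol monoalkyl ethers with the acyl group next to the alkoxy group. No stereocentre is created. The one selectivity needed is regiochemical (aroyl group at C2 beside the methoxy carbon C3, arylethyl arm at C1 beside C6), and it is secured by the matched polarity of the two components; the opposite orientation would pair the nucleophilic diene terminus with the α-carbon, which is not electrophilic. The neutral thermal conditions leave the aryl ketone and both benzyl ethers untouched.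

Step 6
Reactants: 12 [4-(benzyloxy)phenyl]{2-[2-(3-benzyloxyphenyl)ethyl]-4-hydroxy-6-methoxyphenyl}methanone
Product: 13 [4-(benzyloxy)phenyl]{2-[2-(3-benzyloxyphenyl)ethyl]-4,6-dimethoxyphenyl}methanone
Conditions: MeI, K2CO3, acetone, reflux
Reagents that add atoms: iodomethane, CI
Why: Williamson ether synthesis: the phenol of 12, para to the ketone and therefore acidic, is deprotonated by K2CO3 and O-methylated by MeI in an SN2 reaction; there is no other acidic site.

Step 7
Reactants: 13 [4-(benzyloxy)phenyl]{2-[2-(3-benzyloxyphenyl)ethyl]-4,6-dimethoxyphenyl}methanone
Product: 14 [4-(benzyloxy)phenyl]{2-[2-(3-benzyloxyphenyl)ethyl]-4,6-dimethoxyphenyl}methanol (racemic)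
Conditions: LiAlH4, THF, 0 °C → rt; aq. potassium sodium tartrate work-up
Reagents that add atoms: none
Why: Hydride addition to a diaryl ketone; LiAlH4 is chosen over a borohydride because the carbonyl is flanked by a 2,6-disubstituted ring and deactivated by alkoxy groups on both rings. The new stereocentre at C7 forms as a racemate and is deleted in step 8; benzyl and methyl ethers are inert.

Step 8
Reactants: 14 [4-(benzyloxy)phenyl]{2-[2-(3-benzyloxyphenyl)ethyl]-4,6-dimethoxyphenyl}methanol
Product: 15 2-[4-(benzyloxy)benzyl]-1-{2-[3-(benzyloxy)phenyl]ethyl}-3,5-dimethoxybenzene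
Conditions: Et3SiH (3 equiv), then CF3CO2H (3 equiv) added slowly, CH2Cl2, –20 → 0 °C
Reagents that add atoms: none
Why: Ionic hydrogenation: CF3CO2H ionises the carbinol to a benzhydryl cation stabilised by the ortho and para methoxy groups of ring A and the para benzyloxy group of ring C, and Et3SiH, present in excess before the acid is added, delivers hydride to C7. Intermolecular hydride capture of such a cation should be much faster than attack by the tethered ring B, and aryl benzyl ethers survive brief exposure to dilute CF3CO2H at or below 0 °C.

Step 9
Reactants: 15 2-[4-(benzyloxy)benzyl]-1-{2-[3-(benzyloxy)phenyl]ethyl}-3,5-dimethoxybenzene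
Product: 16 gymconopin D, 3-{2-[2-(4-hydroxybenzyl)-3,5-dimethoxyphenyl]ethyl}phenol
Conditions: H2 (1 atm), 10% Pd/C, EtOAc/MeOH, rt
Reagents that add atoms: none
Why: Hydrogenolysis of the two aryl benzyl ethers over palladium on carbon; aryl methyl ethers, the diarylmethane C–C bonds and the arenes are untouched at atmospheric pressure and room temperature.

## Compound list

1 | 1-(trimethylsilyl)propyne | CC#C[Si](C)(C)C | starting material
2 | 3-(benzyloxy)benzyl bromide | BrCc1cccc(OCc2ccccc2)c1 | starting material
3 | 3-(trimethylsilyl)prop-2-yn-1-yllithium (lithiated 1, not isolated) | [Li]CC#C[Si](C)(C)C | intermediate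
4 | {4-[3-(benzyloxy)phenyl]but-1-yn-1-yl}trimethylsilane | C[Si](C)(C)C#CCCc1cccc(OCc2ccccc2)c1 | intermediate
5 | 1-(benzyloxy)-3-(but-3-yn-1-yl)benzene | C#CCCc1cccc(OCc2ccccc2)c1 | intermediate
6 | 4-(benzyloxy)benzoyl chloride | O=C(Cl)c1ccc(OCc2ccccc2)cc1 | starting material
7 | 1-[4-(benzyloxy)phenyl]-5-[3-(benzyloxy)phenyl]pent-2-yn-1-one | O=C(C#CCCc1cccc(OCc2ccccc2)c1)c1ccc(OCc2ccccc2)cc1 | intermediate
8 | 4,4-dimethoxybut-3-en-2-one | CC(=O)C=C(OC)OC | starting material
9 | 1,1-dimethoxy-3-(trimethylsilyloxy)buta-1,3-diene | COC(OC)=CC(=C)O[Si](C)(C)C | intermediate
10 | [4-(benzyloxy)phenyl]{2-[2-(3-benzyloxyphenyl)ethyl]-6,6-dimethoxy-4-(trimethylsilyloxy)cyclohexa-1,4-dien-1-yl}methanone (not isolated) | COC1(OC)C=C(O[Si](C)(C)C)CC(CCc2cccc(OCc3ccccc3)c2)=C1C(=O)c1ccc(OCc2ccccc2)cc1 | intermediate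
11 | [4-(benzyloxy)phenyl]{2-[2-(3-benzyloxyphenyl)ethyl]-6-methoxy-4-(trimethylsilyloxy)phenyl}methanone (not isolated) | COc1cc(O[Si](C)(C)C)cc(CCc2cccc(OCc3ccccc3)c2)c1C(=O)c1ccc(OCc2ccccc2)cc1 | intermediate
12 | [4-(benzyloxy)phenyl]{2-[2-(3-benzyloxyphenyl)ethyl]-4-hydroxy-6-methoxyphenyl}methanone | COc1cc(O)cc(CCc2cccc(OCc3ccccc3)c2)c1C(=O)c1ccc(OCc2ccccc2)cc1 | intermediate
13 | [4-(benzyloxy)phenyl]{2-[2-(3-benzyloxyphenyl)ethyl]-4,6-dimethoxyphenyl}methanone | COc1cc(OC)cc(CCc2cccc(OCc3ccccc3)c2)c1C(=O)c1ccc(OCc2ccccc2)cc1 | intermediate
14 | [4-(benzyloxy)phenyl]{2-[2-(3-benzyloxyphenyl)ethyl]-4,6-dimethoxyphenyl}methanol (racemic) | COc1cc(OC)cc(CCc2cccc(OCc3ccccc3)c2)c1C(O)c1ccc(OCc2ccccc2)cc1 | intermediate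
15 | 2-[4-(benzyloxy)benzyl]-1-{2-[3-(benzyloxy)phenyl]ethyl}-3,5-dimethoxybenzene | COc1cc(OC)cc(CCc2cccc(OCc3ccccc3)c2)c1Cc1ccc(OCc2ccccc2)cc1 | intermediate
16 | gymconopin D, 3-{2-[2-(4-hydroxybenzyl)-3,5-dimethoxyphenyl]ethyl}phenol | COc1cc(CCc2cccc(O)c2)c(Cc2ccc(O)cc2)c(OC)c1 | target

## Step count and risks

Total step count: 9. Longest linear sequence: 8 steps (steps 1, 2, 3, 5, 6, 7, 8, 9); the diene branch (step 4) joins at step 5.

**Step 5 (key step).** The internal, β-alkyl-substituted ynone may react slowly, so that thermal decomposition or adventitious hydrolysis of the ketene acetal diene outruns cycloaddition. Alternatively the first C–C bond may form by conjugate addition at C1 without ring closure at C3. The fallback gives up the benzannulation and sets out from bromide 2. Heating 2 with P(OEt)3 (Michaelis–Arbuzov reaction) would give diethyl [3-(benzyloxy)benzyl]phosphonate F1. Horner–Wadsworth–Emmons olefination of purchased 3,5-dimethoxybenzaldehyde F2 (NaH, THF) would give (E)-1-(benzyloxy)-3-[2-(3,5-dimethoxyphenyl)ethenyl]benzene F3. Diimide reduction (TsNHNH2, NaOAc, aqueous THF, reflux), which spares benzyl ethers, would give 1-(benzyloxy)-3-[2-(3,5-dimethoxyphenyl)ethyl]benzene F4. Friedel–Crafts acylation of F4 with acid chloride 6 (SnCl4, CH2Cl2, –20 → 0 °C) should go ortho to the chain and para to a methoxy group, and the route is rejoined at ketone 13. The price is that regiochemistry again depends on arene substitution, and the Lewis acid must stay mild enough for the benzyl ethers.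

**Step 3.** Copper-mediated oxidative dimerisation of alkyne 5, hydrolysis of the acid chloride, or amine addition to the product ynone may erode the coupling. The fallback sets out from alkyne 5. Deprotonation with n-BuLi (THF, –78 °C) and addition to purchased 4-(benzyloxy)benzaldehyde F5 would give racemic 1-[4-(benzyloxy)phenyl]-5-[3-(benzyloxy)phenyl]pent-2-yn-1-ol F6. Oxidation with activated MnO2 in CH2Cl2 would return to ynone 7.

**Step 7.** Hydride delivery may be slow or incomplete because the carbonyl is shielded by the 2,6-disubstituted ring, and the electron-rich carbinol may ionise during work-up. The fallback sets out from ketone 13 and applies ionic hydrogenation to the carbonyl group itself (Et3SiH, CF3CO2H, CH2Cl2, rt), so that protonation rather than nucleophilic attack activates the hindered ketone. It comes back at 15 and makes no new compound, which is entered below as F0.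

**Step 8.** The benzhydryl cation may be intercepted by ring B (intramolecular Friedel–Crafts alkylation closing a seven-membered ring) or by a second molecule of carbinol, and the acid may loosen the benzyl ethers. The fallback sets out from carbinol 14 and avoids the free cation. Hydrogenolysis over Pd/C (H2, EtOAc/EtOH, rt) would cleave the doubly benzylic C–O bond together with both benzyl ethers. It comes back at target 16 and makes no new compound, which is entered below as F0.

## Further compounds

F1 | step 5 | diethyl [3-(benzyloxy)benzyl]phosphonate | CCOP(=O)(Cc1cccc(OCc2ccccc2)c1)OCC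
F2 | step 5 | 3,5-dimethoxybenzaldehyde (purchased) | COc1cc(C=O)cc(OC)c1
F3 | step 5 | (E)-1-(benzyloxy)-3-[2-(3,5-dimethoxyphenyl)ethenyl]benzene | COc1cc(/C=C/c2cccc(OCc3ccccc3)c2)cc(OC)c1
F4 | step 5 | 1-(benzyloxy)-3-[2-(3,5-dimethoxyphenyl)ethyl]benzene | COc1cc(CCc2cccc(OCc3ccccc3)c2)cc(OC)c1
F5 | step 3 | 4-(benzyloxy)benzaldehyde (purchased) | O=Cc1ccc(OCc2ccccc2)cc1
F6 | step 3 | 1-[4-(benzyloxy)phenyl]-5-[3-(benzyloxy)phenyl]pent-2-yn-1-ol (racemic) | OC(C#CCCc1cccc(OCc2ccccc2)c1)c1ccc(OCc2ccccc2)cc1
F0 | step 7 | none | none
F0 | step 8 | none | none
A1 | alternative 1 | 2-{1-[2-(4-benzyloxybenzyl)-3,5-dimethoxyphenyl]-2-[3-(benzyloxy)phenyl]ethyl}-4,4,5,5-tetramethyl-1,3,2-dioxaborolane (one enantiomer drawn; the centre is erased on protodeboronation) | COc1cc([C@@H](Cc2cccc(OCc3ccccc3)c2)B2OC(C)(C)C(C)(C)O2)c(Cc2ccc(OCc3ccccc3)cc2)c(OC)c1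
A2 | alternative 1 | 1-bromo-2-[4-(benzyloxy)benzyl]-3,5-dimethoxybenzene | COc1cc(Br)c(Cc2ccc(OCc3ccccc3)cc2)c(OC)c1
A3 | alternative 1 | 4,4,5,5-tetramethyl-2-vinyl-1,3,2-dioxaborolane | C=CB1OC(C)(C)C(C)(C)O1
A4 | alternative 1 | 3-(benzyloxy)phenyl trifluoromethanesulfonate | O=S(=O)(Oc1cccc(OCc2ccccc2)c1)C(F)(F)F
A5 | alternative 2 | methyl 2-[2-(3-benzyloxyphenyl)ethyl]-4,6-dimethoxybenzoate | COC(=O)c1c(CCc2cccc(OCc3ccccc3)c2)cc(OC)cc1OC
A6 | alternative 2 | methyl 6-[2-(3-benzyloxyphenyl)ethyl]-4-methoxy-2-oxo-2H-pyran-5-carboxylate | COC(=O)C1=C(CCc2cccc(OCc3ccccc3)c2)OC(=O)C=C1OC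
A7 | alternative 2 | 1,1-dimethoxyethene | C=C(OC)OC
A8 | alternative 3 | 4-[4-(benzyloxy)benzyl]-5-[2-(3-benzyloxyphenyl)ethyl]benzene-1,3-diol | Oc1cc(O)c(Cc2ccc(OCc3ccccc3)cc2)c(CCc2cccc(OCc3ccccc3)c2)c1
A9 | alternative 3 | tert-butyl 2-[4-(benzyloxy)benzyl]-9-[3-(benzyloxy)phenyl]-3,5,7-trioxononanoate | CC(C)(C)OC(=O)C(Cc1ccc(OCc2ccccc2)cc1)C(=O)CC(=O)CC(=O)CCc1cccc(OCc2ccccc2)c1
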